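**Plan**
- Cuts, in retrosynthetic order: the ring B–CH bond and the CH–CH2OH bond of the α-aryl-β-hydroxy ketone; both ArCH–O bonds of the furofuran, exchanged for one ArCH–CHAr bond; the two cyclobutane bonds of a crossed [2+2]; the C2–C3 bond of the dihydrobenzofuran.
- Enabling feature: C3a and C6a of the furo[3,4-c]furan and the bond between them are the β,β' unit of a head-to-head cinnamyl dimer, and the two ArCH–O carbons (C1, C4) become 1,2-neighbours on a cyclobutane whose doubly benzylic bond can be cut oxidatively.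
- Forward order of rings: dihydrobenzofuran (carbenoid C–H insertion), then cyclobutane ([2+2] of the ring A cinnamoyl imidazole with the ring B cinnamyl ether), then both tetrahydrofuran rings at once (oxidative opening of the cyclobutane diol), then the ketone arm on the ring B bromide (enolate arylation, hydroxymethylation), then desilylation.
- Stereochemistry: the cis-(2S,3S) dihydrobenzofuran comes from the chiral dirhodium catalyst; the ring-fusion carbons (3aR,6aR) from the chiral Sc–pybox complex; C1 and C4 (S,S) from substrate control in the ring opening; the (S) α-aryl ketone carbon from a chiral Sc–bipyridine hydroxymethylation.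

Key step: step 16

Remark on the target: read from its SMILES, the dihydrobenzofuran is 2,3-cis (2S,3S), the furofuran is (1S,3aR,4S,6aR) with both aryl groups exo as in (+)-pinoresinol, and the α-aryl ketone carbon is (S); the route is built for exactly this isomer.
Assumption: the ligand antipodes named in steps 7 and 24 are taken to give the configurations drawn; if the sense of induction is the opposite in either of them, the mirror-image ligand is used there.
Abbreviations: TIPS = triisopropylsilyl, TBS = tert-butyldimethylsilyl, TES = triethylsilyl; ArG = 3-methoxy-4-(TIPS-oxy)phenyl; ArB = 3-bromo-5-methoxy-4-(TIPS-oxy)phenyl; DHB = (2S,3S)-7-methoxy-2-ArG-3-(TIPS-oxymethyl)-2,3-dihydro-1-benzofuran-5-yl (2,3-cis); ring A = benzene ring of the dihydrobenzofuran, ring B = the brominated guaiacyl ring, ring D = the aryl ketone ring.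

**Route**

Step 1
Reactants: 1 vanillin
Product: 2 3-methoxy-4-(TIPS-oxy)benzaldehyde
Conditions: i-Pr3SiCl, imidazole, DMF, rt
Reagents that add atoms: triisopropylsilyl chloride, CC(C)[Si](Cl)(C(C)C)C(C)C
Why: Imidazole-promoted silylation of the phenol gives an aryl silyl ether that tolerates the bases and hydrides used later and is removable with fluoride at the end.

Step 2
Reactants: 2 3-methoxy-4-(TIPS-oxy)benzaldehyde
Product: 3 [3-methoxy-4-(TIPS-oxy)phenyl]methanol
Conditions: NaBH4, MeOH, 0 °C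
Reagents that add atoms: none
Why: Borohydride reduction of the aldehyde gives the benzylic alcohol and leaves the aryl silyl ether untouched.

Step 3
Reactants: 3 [3-methoxy-4-(TIPS-oxy)phenyl]methanol; 4 5-bromo-2-hydroxy-3-methoxybenzaldehyde
Product: 5 5-bromo-3-methoxy-2-{[3-methoxy-4-(TIPS-oxy)benzyl]oxy}benzaldehyde
Conditions: PPh3, DIAD, THF, 0 °C → rt
Reagents that add atoms: none
Why: Mitsunobu etherification alkylates the acidic ortho-formyl phenol with the primary benzylic alcohol and avoids an unstable 4-silyloxybenzyl halide.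

Step 4
Reactants: 5 5-bromo-3-methoxy-2-{[3-methoxy-4-(TIPS-oxy)benzyl]oxy}benzaldehyde
Product: 6 5-bromo-1-methoxy-3-(2-methoxyethenyl)-2-{[3-methoxy-4-(TIPS-oxy)benzyl]oxy}benzene (E/Z mixture)
Conditions: MeOCH2PPh3Cl, KN(SiMe3)2, THF, 0 °C → rt
Reagents that add atoms: (methoxymethyl)triphenylphosphonium chloride, COC[P+](c1ccccc1)(c1ccccc1)c1ccccc1.[Cl-]
Why: Wittig methoxymethylenation of the aryl aldehyde installs the extra carbon as an enol ether, whose geometry is irrelevant.

Step 5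
Reactants: 6 enol ether
Product: 7 methyl 2-(5-bromo-3-methoxy-2-{[3-methoxy-4-(TIPS-oxy)benzyl]oxy}phenyl)acetate
Conditions: pyridinium chlorochromate (C5H5NH[CrO3Cl]), NaOAc, CH2Cl2, rt
Reagents that add atoms: pyridinium chlorochromate, [O-][Cr](=O)(=O)Cl.c1cc[nH+]cc1
Why: Chlorochromate oxidation of an enol ether gives the ester directly, completing the one-carbon homologation to the arylacetate under buffered, non-hydrolytic conditions.

Step 6
Reactants: 7 methyl arylacetate
Product: 8 methyl 2-diazo-2-(5-bromo-3-methoxy-2-{[3-methoxy-4-(TIPS-oxy)benzyl]oxy}phenyl)acetate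
Conditions: 4-acetamidobenzenesulfonyl azide, DBU, MeCN, 0 °C → rt
Reagents that add atoms: 4-acetamidobenzenesulfonyl azide, CC(=O)Nc1ccc(cc1)S(=O)(=O)N=[N+]=[N-]
Why: Regitz diazo transfer to the benzylic, ester-activated methylene gives the aryldiazoacetate needed as donor/acceptor carbene precursor.

Step 7
Reactants: 8 aryldiazoacetate
Product: 9 methyl (2S,3R)-5-bromo-7-methoxy-2-ArG-2,3-dihydro-1-benzofuran-3-carboxylate (2,3-cis)
Conditions: Rh2(R-PTTL)4 (dirhodium tetrakis[N-phthaloyl-(R)-tert-leucinate], 1 mol %), toluene, −60 °C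
Reagents that add atoms: none
Why: Intramolecular 1,5 C–H insertion of the dirhodium carbenoid into the electron-rich benzylic ether C–H closes the dihydrofuran ring, the concerted insertion giving the kinetic 2,3-cis ester and the chiral carboxylate ligands setting C2 and C3 together.

Step 8
Reactants: 9 cis ester
Product: 10 [(2S,3S)-5-bromo-7-methoxy-2-ArG-2,3-dihydro-1-benzofuran-3-yl]methanol (2,3-cis)
Conditions: i-Bu2AlH, CH2Cl2, −78 → −20 °C; Rochelle salt
Reagents that add atoms: none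
Why: Hydride reduction of the ester with a non-basic aluminium hydride does not enolise C3, so the cis relationship is carried into the alcohol (the descriptor at C3 changes only by priority).

Step 9
Reactants: 10 cis alcohol
Product: 11 (2S,3S)-5-bromo-7-methoxy-2-ArG-3-(TIPS-oxymethyl)-2,3-dihydro-1-benzofuran (DHB–Br)
Conditions: i-Pr3SiCl, imidazole, DMF, rt
Reagents that add atoms: triisopropylsilyl chloride, CC(C)[Si](Cl)(C(C)C)C(C)C
Why: Silylation of the primary alcohol gives an ether that survives the acidic TBS cleavage of step 19 and leaves with the aryl silyl ethers at the end.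

Step 10
Reactants: 11 DHB–Br
Product: 12 (E)-N-methoxy-N-methyl-3-(DHB)prop-2-enamide
Conditions: Pd2(dba)3 (2.5 mol %), [(t-Bu)3PH]BF4, Cy2NMe, dioxane, 80 °C
Reagents that add atoms: N-methoxy-N-methylacrylamide, C=CC(=O)N(C)OC
Why: Heck reaction of the electron-rich aryl bromide with the acrylamide gives the (E)-cinnamoyl Weinreb amide through syn insertion and syn β-hydride elimination, without base-labile steps.

Step 11
Reactants: 12 Weinreb amide
Product: 13 (E)-1-(1-methyl-1H-imidazol-2-yl)-3-(DHB)prop-2-en-1-one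
Conditions: 1-methylimidazole, n-BuLi, THF, −78 °C; then 12, −78 → 0 °C; H2O
Reagents that add atoms: 1-methylimidazole, Cn1ccnc1
Why: Weinreb ketone synthesis: 2-lithio-1-methylimidazole adds once, in 1,2 fashion, to the N-methoxy-N-methyl amide and the chelated adduct releases the enone only on work-up.

Step 12
Reactants: 14 5-bromovanillin
Product: 15 3-bromo-5-methoxy-4-(TIPS-oxy)benzaldehyde
Conditions: i-Pr3SiOTf, 2,6-lutidine, CH2Cl2, 0 °C → rt
Reagents that add atoms: triisopropylsilyl triflate, CC(C)[Si](OS(=O)(=O)C(F)(F)F)(C(C)C)C(C)C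
Why: The silyl triflate silylates the doubly ortho-substituted phenol, which the chloride would silylate only slowly.

Step 13
Reactants: 15 silylated bromovanillin
Product: 16 ethyl (E)-3-(ArB)prop-2-enoate
Conditions: (EtO)2P(O)CH2CO2Et, LiCl, DBU, MeCN, rt
Reagents that add atoms: triethyl phosphonoacetate, CCOC(=O)CP(=O)(OCC)OCC
Why: Horner–Wadsworth–Emmons olefination under the mild LiCl/amine variant gives the (E)-cinnamate without endangering the aryl silyl ether.

Step 14
Reactants: 16 cinnamate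
Product: 17 (E)-3-(ArB)prop-2-en-1-ol
Conditions: i-Bu2AlH, CH2Cl2, −78 °C
Reagents that add atoms: none
Why: 1,2-Reduction of the enoate with the aluminium hydride gives the allylic alcohol with the (E) alkene and the aryl bromide intact.

Step 15
Reactants: 17 cinnamyl alcohol
Product: 18 (E)-tert-butyldimethyl{[3-(ArB)prop-2-en-1-yl]oxy}silane
Conditions: t-BuMe2SiCl, imidazole, CH2Cl2, rt
Reagents that add atoms: tert-butyldimethylsilyl chloride, CC(C)(C)[Si](C)(C)Cl
Why: Silylation of the allylic alcohol gives a TBS ether that is inert to the Lewis acid of the key step and can later be removed selectively beside the TIPS ethers.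

Step 16
Reactants: 13 ring A cinnamoyl imidazole; 18 ring B cinnamyl TBS ether
Product: 19 [(1R,2S,3S,4R)-2-(DHB)-3-(ArB)-4-(TBS-oxymethyl)cyclobutyl](1-methyl-1H-imidazol-2-yl)methanone (all-trans)
Conditions: Sc(OTf)3 (10 mol %), t-Bu-pybox (15 mol %, the antipode that furnishes the (1R,2S,3S,4R) cyclobutane), Ru(bpy)3(PF6)2 (2.5 mol %), 18 (3 equiv), i-PrOAc/MeCN 3:1, degassed, blue LEDs, 0 °C
Reagents that add atoms: none
Why: Proposed new method: chelation of the acylimidazole (imidazole N3 and carbonyl O) to the Sc(OTf)3–pybox complex lowers the enone triplet energy so that excited Ru(bpy)3(PF6)2 transfers energy only to bound 13, whose triplet adds through its carbonyl-bearing alkene carbon to the CH2OTBS-bearing carbon of 18 to give a 1,4-diradical that is benzylic at both ends. The closest known reaction type is the chiral-Lewis-acid-catalysed, triplet-sensitised crossed [2+2] photocycloaddition of chelating aryl enones (2-acylimidazoles, 2'-hydroxychalcones) with terminal styrenes; a 1,2-disubstituted cinnamyl ether as partner and an all-trans tetrasubstituted product are the extension. The only ring formed, the cyclobutane, closes by collapse of the 1,4-diradical after intersystem crossing, the ArCH–CHAr bond being made last. The acyl-bearing carbon is set by the tert-butyl-pybox ligand, which shields one face of the bound enone; the CH2OTBS carbon is set in the same first bond formation by approach of the alkene with its substituents turned away from the metal complex, mismatched diradicals being able to revert to the alkenes; the two ArCH carbons are set in the closure, where the freely rotating benzylic radicals take up the all-trans arrangement. The step needs cross- over homo-dimerisation and head-to-head regiochemistry: only scandium-bound 13 is within reach of the sensitiser, 18 is used in excess, and bonding from the enone α-carbon is the only mode that leaves both radicals benzylic.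

Step 17
Reactants: 19 cyclobutyl acylimidazole
Product: 21 methyl (1R,2S,3S,4R)-2-(DHB)-3-(ArB)-4-(TBS-oxymethyl)cyclobutane-1-carboxylate, via acylimidazolium triflate 20 (not isolated)
Conditions: MeOTf, 4 Å molecular sieves, CH2Cl2, rt; then MeOH, DBU, 0 °C
Reagents that add atoms: methyl triflate, COS(=O)(=O)C(F)(F)F (N-methyl group of 20); methanol, CO (methoxy group of 21)
Why: N-Methylation turns the acylimidazole into an acylimidazolium acyl donor that methanol cleaves by acyl substitution, and because the all-trans ester is the thermodynamic epimer the brief exposure to amine base puts no stereocentre at risk.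

Step 18
Reactants: 21 cyclobutane methyl ester
Product: 22 [(1R,2S,3S,4R)-2-(DHB)-3-(ArB)-4-(TBS-oxymethyl)cyclobutyl]methanol
Conditions: i-Bu2AlH, CH2Cl2, −78 → 0 °C
Reagents that add atoms: none
Why: Ester reduction with the aluminium hydride gives the first hydroxymethyl arm and leaves aryl bromide and silyl ethers intact.

Step 19
Reactants: 22 mono-alcohol
Product: 23 [(1R,2R,3S,4S)-3-(DHB)-4-(ArB)cyclobutane-1,2-diyl]dimethanol (all-trans)
Conditions: PPTS, MeOH/CH2Cl2, rt
Reagents that add atoms: none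
Why: Acid-catalysed methanolysis removes the primary TBS ether selectively, the bulkier primary and aryl TIPS ethers being stable to pyridinium tosylate.

Step 20
Reactants: 23 cyclobutane diol
Product: 24 (1S,3aR,4S,6aR)-1-(ArB)-4-(DHB)tetrahydro-1H,3H-furo[3,4-c]furan
Conditions: (4-BrC6H4)3N SbCl6 (tris(4-bromophenyl)aminium hexachloroantimonate, 2.2 equiv), 2,6-di-tert-butylpyridine (3 equiv), CH2Cl2, −40 → 0 °C
Reagents that add atoms: none
Why: Proposed new method: one-electron oxidation of the electron-rich ring A arene by the aminium salt gives a radical cation that is delocalised into the strained, doubly benzylic ArCH–CHAr bond; this bond breaks to a distonic 1,4-radical cation, the benzylic cation is captured by the hydroxymethyl group on the far ring-fusion carbon to close the first five-membered ether, the remaining benzylic radical is oxidised by the second equivalent and captured by the other hydroxyl, so that the trans-diol gives the cis-fused bicycle with untouched ring-fusion carbons and with both aryl groups placed on the convex face under substrate control; the closest known reaction types are the nucleophile-assisted ring opening of arylcyclopropane and arylcyclobutane radical cations and the capture of alkoxystyrene-dimer radical cations by oxygen nucleophiles.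

Step 21
Reactants: 25 acetovanillone
Product: 26 1-(ArG)ethanone
Conditions: i-Pr3SiCl, imidazole, DMF, rt
Reagents that add atoms: triisopropylsilyl chloride, CC(C)[Si](Cl)(C(C)C)C(C)C
Why: Silylation of the phenol masks the acidic OH before enolate chemistry.

Step 22
Reactants: 24 furofuran aryl bromide; 26 1-(ArG)ethanone
Product: 27 1-(ArG)-2-{3-methoxy-2-(TIPS-oxy)-5-[(1S,3aR,4S,6aR)-4-(DHB)tetrahydro-1H,3H-furo[3,4-c]furan-1-yl]phenyl}ethanone
Conditions: Pd2(dba)3 (2.5 mol %), XPhos (6 mol %), K3PO4, toluene, 90 °C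
Reagents that add atoms: none
Why: Palladium-catalysed α-arylation of the methyl ketone enolate joins ring B to the ketone arm; the bulky biaryl phosphine copes with the ortho-silyloxy bromide, the phosphate base spares the aryl silyl ethers, and no stereocentre is enolisable at this stage.

Step 23
Reactants: 27 deoxybenzoin
Product: 28 (Z)-trimethylsilyl enol ether of 27
Conditions: Me3SiOTf, Et3N, CH2Cl2, 0 °C
Reagents that add atoms: trimethylsilyl triflate, C[Si](C)(C)OS(=O)(=O)C(F)(F)F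
Why: Soft enolisation with silyl triflate and amine gives the conjugated (Z)-silyl enol ether of the aryl benzyl ketone, the defined geometry needed for face-selective aldol addition.

Step 24
Reactants: 28 silyl enol ether
Product: 29 (2S)-3-hydroxy-1-(ArG)-2-{3-methoxy-2-(TIPS-oxy)-5-[(1S,3aR,4S,6aR)-4-(DHB)tetrahydro-1H,3H-furo[3,4-c]furan-1-yl]phenyl}propan-1-one
Conditions: Sc(OTf)3 (10 mol %), (S,S)-6,6'-bis(1-hydroxy-2,2-dimethylpropyl)-2,2'-bipyridine (12 mol %), aq. HCHO, DME/H2O 9:1, −20 °C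
Reagents that add atoms: formaldehyde, C=O
Why: Mukaiyama-type aldol hydroxymethylation of the silicon enolate with aqueous formaldehyde under a chiral scandium–bipyridine complex, in which the ligand selects the enol-ether face and so sets the (S) centre, while the cold, non-basic medium keeps the new α-aryl ketone stereocentre from enolising.

Step 25
Reactants: 29 tetrakis-TIPS hydroxy ketone
Product: 30 CNP0174045.1, (2S)-3-hydroxy-1-(4-hydroxy-3-methoxyphenyl)-2-{2-hydroxy-3-methoxy-5-[(1S,3aR,4S,6aR)-4-{(2S,3S)-2-(4-hydroxy-3-methoxyphenyl)-3-(hydroxymethyl)-7-methoxy-2,3-dihydro-1-benzofuran-5-yl}tetrahydro-1H,3H-furo[3,4-c]furan-1-yl]phenyl}propan-1-one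
Conditions: n-Bu4NF, AcOH (1:1), THF, 0 °C → rt
Reagents that add atoms: none
Why: Fluoride desilylation buffered with acetic acid frees the three phenols and the primary alcohol while keeping the medium too weakly basic to enolise the α-aryl ketone or open the cis-dihydrobenzofuran.

**Compound list**

1 | vanillin | COc1cc(C=O)ccc1O | starting material
2 | 3-methoxy-4-(TIPS-oxy)benzaldehyde | COc1cc(C=O)ccc1O[Si](C(C)C)(C(C)C)C(C)C | intermediate
3 | [3-methoxy-4-(TIPS-oxy)phenyl]methanol | COc1cc(CO)ccc1O[Si](C(C)C)(C(C)C)C(C)C | intermediate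
4 | 5-bromo-2-hydroxy-3-methoxybenzaldehyde | COc1cc(Br)cc(C=O)c1O | starting material
5 | 5-bromo-3-methoxy-2-{[3-methoxy-4-(TIPS-oxy)benzyl]oxy}benzaldehyde | COc1cc(Br)cc(C=O)c1OCc1ccc(O[Si](C(C)C)(C(C)C)C(C)C)c(OC)c1 | intermediate
6 | 5-bromo-1-methoxy-3-(2-methoxyethenyl)-2-{[3-methoxy-4-(TIPS-oxy)benzyl]oxy}benzene (E/Z mixture) | COC=Cc1cc(Br)cc(OC)c1OCc1ccc(O[Si](C(C)C)(C(C)C)C(C)C)c(OC)c1 | intermediate
7 | methyl 2-(5-bromo-3-methoxy-2-{[3-methoxy-4-(TIPS-oxy)benzyl]oxy}phenyl)acetate | COC(=O)Cc1cc(Br)cc(OC)c1OCc1ccc(O[Si](C(C)C)(C(C)C)C(C)C)c(OC)c1 | intermediate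
8 | methyl 2-diazo-2-(5-bromo-3-methoxy-2-{[3-methoxy-4-(TIPS-oxy)benzyl]oxy}phenyl)acetate | COC(=O)C(=[N+]=[N-])c1cc(Br)cc(OC)c1OCc1ccc(O[Si](C(C)C)(C(C)C)C(C)C)c(OC)c1 | intermediate
9 | methyl (2S,3R)-5-bromo-7-methoxy-2-ArG-2,3-dihydro-1-benzofuran-3-carboxylate (cis) | Brc1cc(OC)c2c(c1)[C@@H](C(=O)OC)[C@@H](c1ccc(O[Si](C(C)C)(C(C)C)C(C)C)c(OC)c1)O2 | intermediate
10 | [(2S,3S)-5-bromo-7-methoxy-2-ArG-2,3-dihydro-1-benzofuran-3-yl]methanol (cis) | Brc1cc(OC)c2c(c1)[C@@H](CO)[C@@H](c1ccc(O[Si](C(C)C)(C(C)C)C(C)C)c(OC)c1)O2 | intermediate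
11 | (2S,3S)-5-bromo-7-methoxy-2-ArG-3-(TIPS-oxymethyl)-2,3-dihydro-1-benzofuran (DHB–Br) | Brc1cc(OC)c2c(c1)[C@@H](CO[Si](C(C)C)(C(C)C)C(C)C)[C@@H](c1ccc(O[Si](C(C)C)(C(C)C)C(C)C)c(OC)c1)O2 | intermediate
12 | (E)-N-methoxy-N-methyl-3-(DHB)prop-2-enamide | CON(C)C(=O)/C=C/c1cc(OC)c2c(c1)[C@@H](CO[Si](C(C)C)(C(C)C)C(C)C)[C@@H](c1ccc(O[Si](C(C)C)(C(C)C)C(C)C)c(OC)c1)O2 | intermediate
13 | (E)-1-(1-methyl-1H-imidazol-2-yl)-3-(DHB)prop-2-en-1-one | Cn1ccnc1C(=O)/C=C/c1cc(OC)c2c(c1)[C@@H](CO[Si](C(C)C)(C(C)C)C(C)C)[C@@H](c1ccc(O[Si](C(C)C)(C(C)C)C(C)C)c(OC)c1)O2 | intermediate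
14 | 5-bromovanillin (3-bromo-4-hydroxy-5-methoxybenzaldehyde) | COc1cc(C=O)cc(Br)c1O | starting material
15 | 3-bromo-5-methoxy-4-(TIPS-oxy)benzaldehyde | COc1cc(C=O)cc(Br)c1O[Si](C(C)C)(C(C)C)C(C)C | intermediate
16 | ethyl (E)-3-(ArB)prop-2-enoate | CCOC(=O)/C=C/c1cc(OC)c(O[Si](C(C)C)(C(C)C)C(C)C)c(Br)c1 | intermediate
17 | (E)-3-(ArB)prop-2-en-1-ol | OC/C=C/c1cc(OC)c(O[Si](C(C)C)(C(C)C)C(C)C)c(Br)c1 | intermediate
18 | (E)-tert-butyldimethyl{[3-(ArB)prop-2-en-1-yl]oxy}silane | CC(C)(C)[Si](C)(C)OC/C=C/c1cc(OC)c(O[Si](C(C)C)(C(C)C)C(C)C)c(Br)c1 | intermediate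
19 | [(1R,2S,3S,4R)-2-(DHB)-3-(ArB)-4-(TBS-oxymethyl)cyclobutyl](1-methyl-1H-imidazol-2-yl)methanone (all-trans) | COc1cc([C@@H]2[C@@H](CO[Si](C)(C)C(C)(C)C)[C@H](C(=O)c5nccn5C)[C@H]2c3cc(OC)c4c(c3)[C@@H](CO[Si](C(C)C)(C(C)C)C(C)C)[C@@H](c3ccc(O[Si](C(C)C)(C(C)C)C(C)C)c(OC)c3)O4)cc(Br)c1O[Si](C(C)C)(C(C)C)C(C)C | intermediate
20 | 2-{[(1R,2S,3S,4R)-2-(DHB)-3-(ArB)-4-(TBS-oxymethyl)cyclobutyl]carbonyl}-1,3-dimethylimidazolium triflate (not isolated) | COc1cc([C@@H]2[C@@H](CO[Si](C)(C)C(C)(C)C)[C@H](C(=O)c5n(C)cc[n+]5C)[C@H]2c3cc(OC)c4c(c3)[C@@H](CO[Si](C(C)C)(C(C)C)C(C)C)[C@@H](c3ccc(O[Si](C(C)C)(C(C)C)C(C)C)c(OC)c3)O4)cc(Br)c1O[Si](C(C)C)(C(C)C)C(C)C.[O-]S(=O)(=O)C(F)(F)F | intermediate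
21 | methyl (1R,2S,3S,4R)-2-(DHB)-3-(ArB)-4-(TBS-oxymethyl)cyclobutane-1-carboxylate | COc1cc([C@@H]2[C@@H](CO[Si](C)(C)C(C)(C)C)[C@H](C(=O)OC)[C@H]2c3cc(OC)c4c(c3)[C@@H](CO[Si](C(C)C)(C(C)C)C(C)C)[C@@H](c3ccc(O[Si](C(C)C)(C(C)C)C(C)C)c(OC)c3)O4)cc(Br)c1O[Si](C(C)C)(C(C)C)C(C)C | intermediate
22 | [(1R,2S,3S,4R)-2-(DHB)-3-(ArB)-4-(TBS-oxymethyl)cyclobutyl]methanol | COc1cc([C@@H]2[C@@H](CO[Si](C)(C)C(C)(C)C)[C@H](CO)[C@H]2c3cc(OC)c4c(c3)[C@@H](CO[Si](C(C)C)(C(C)C)C(C)C)[C@@H](c3ccc(O[Si](C(C)C)(C(C)C)C(C)C)c(OC)c3)O4)cc(Br)c1O[Si](C(C)C)(C(C)C)C(C)C | intermediate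
23 | [(1R,2R,3S,4S)-3-(DHB)-4-(ArB)cyclobutane-1,2-diyl]dimethanol (all-trans) | COc1cc([C@@H]2[C@@H](CO)[C@H](CO)[C@H]2c3cc(OC)c4c(c3)[C@@H](CO[Si](C(C)C)(C(C)C)C(C)C)[C@@H](c3ccc(O[Si](C(C)C)(C(C)C)C(C)C)c(OC)c3)O4)cc(Br)c1O[Si](C(C)C)(C(C)C)C(C)C | intermediate
24 | (1S,3aR,4S,6aR)-1-(ArB)-4-(DHB)tetrahydro-1H,3H-furo[3,4-c]furan | COc1cc([C@H]2OC[C@H]5[C@@H]2CO[C@@H]5c3cc(OC)c4c(c3)[C@@H](CO[Si](C(C)C)(C(C)C)C(C)C)[C@@H](c3ccc(O[Si](C(C)C)(C(C)C)C(C)C)c(OC)c3)O4)cc(Br)c1O[Si](C(C)C)(C(C)C)C(C)C | intermediate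
25 | acetovanillone (1-(4-hydroxy-3-methoxyphenyl)ethanone) | CC(=O)c1ccc(O)c(OC)c1 | starting material
26 | 1-(ArG)ethanone | CC(=O)c1ccc(O[Si](C(C)C)(C(C)C)C(C)C)c(OC)c1 | intermediate
27 | 1-(ArG)-2-{3-methoxy-2-(TIPS-oxy)-5-[(1S,3aR,4S,6aR)-4-(DHB)tetrahydro-1H,3H-furo[3,4-c]furan-1-yl]phenyl}ethanone | COc1cc(C(=O)Cc2cc([C@H]3OC[C@H]4[C@@H]3CO[C@@H]4c3cc(OC)c4c(c3)[C@@H](CO[Si](C(C)C)(C(C)C)C(C)C)[C@@H](c3ccc(O[Si](C(C)C)(C(C)C)C(C)C)c(OC)c3)O4)cc(OC)c2O[Si](C(C)C)(C(C)C)C(C)C)ccc1O[Si](C(C)C)(C(C)C)C(C)C | intermediate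
28 | (Z)-trimethylsilyl enol ether of 27 | COc1cc(/C(O[Si](C)(C)C)=C/c2cc([C@H]3OC[C@H]4[C@@H]3CO[C@@H]4c3cc(OC)c4c(c3)[C@@H](CO[Si](C(C)C)(C(C)C)C(C)C)[C@@H](c3ccc(O[Si](C(C)C)(C(C)C)C(C)C)c(OC)c3)O4)cc(OC)c2O[Si](C(C)C)(C(C)C)C(C)C)ccc1O[Si](C(C)C)(C(C)C)C(C)C | intermediate
29 | (2S)-3-hydroxy-1-(ArG)-2-{3-methoxy-2-(TIPS-oxy)-5-[(1S,3aR,4S,6aR)-4-(DHB)tetrahydro-1H,3H-furo[3,4-c]furan-1-yl]phenyl}propan-1-one | COc1cc(C(=O)[C@H](CO)c2cc([C@H]3OC[C@H]4[C@@H]3CO[C@@H]4c3cc(OC)c4c(c3)[C@@H](CO[Si](C(C)C)(C(C)C)C(C)C)[C@@H](c3ccc(O[Si](C(C)C)(C(C)C)C(C)C)c(OC)c3)O4)cc(OC)c2O[Si](C(C)C)(C(C)C)C(C)C)ccc1O[Si](C(C)C)(C(C)C)C(C)C | intermediate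
30 | CNP0174045.1 | COc1cc(C(=O)[C@H](CO)c2cc([C@H]3OC[C@H]4[C@@H]3CO[C@@H]4c3cc(OC)c4c(c3)[C@@H](CO)[C@@H](c3ccc(O)c(OC)c3)O4)cc(OC)c2O)ccc1O | target

**Step count and risks**

Total step count: 25. Longest linear sequence: 20 steps (steps 1–11, 16–20, 22–25).

Steps most likely to fail:

Step 16. The triplet enone may relax by E/Z isomerisation faster than the hindered 1,2-disubstituted alkene traps it, or the first C–C bond may form with poor simple diastereoselectivity or facial control, so that little all-trans head-to-head adduct of the right absolute sense results. The fallback uses a known reaction, the hole-catalysed crossed [2+2] cycloaddition of two electron-rich styrenes, which gives all-trans head-to-head 1,2-diarylcyclobutanes. It sets out from aryl bromide 11 and cinnamyl ether 18. Suzuki–Miyaura coupling of 11 with (E)-3-(tert-butyldimethylsilyloxy)prop-1-enylboronic acid pinacol ester (Pd(dppf)Cl2, K3PO4, dioxane/H2O, 80 °C) would give the ring A cinnamyl silyl ether F1. Irradiating F1 with an excess of 18 and Ru(bpz)3(PF6)2 (visible light, air, MeNO2) should oxidise the more electron-rich F1 to its radical cation, which adds to 18 and closes to the bis(silyloxymethyl)cyclobutane F2. This variant does not control absolute configuration at the four-membered ring; because ring A is already enantiopure, the two all-trans adducts are diastereomers and would be separated by chromatography. Removal of both TBS groups under the conditions of step 19 then gives diol 23, where the route is rejoined.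

Step 20. The cyclobutane radical cation may fragment to two cinnamyl alcohols (cycloreversion) instead of being captured, the electron-rich product may be oxidised further, or cation capture may occur with poor facial selectivity and give the endo-aryl (epi) furofuran. The fallback is a known furofuran lignan construction: tandem conjugate addition–aldol reaction on a chiral γ-alkoxybutenolide, then reduction and cyclodehydration. It sets out from aryl bromide 11 and aldehyde 15. Bromine–lithium exchange on 11 (n-BuLi, THF, −78 °C) and DMF give the ring A aldehyde F3, which propane-1,3-dithiol and catalytic iodine convert into the dithiane F4. Lithiated F4 adds to (5R)-5-(l-menthyloxy)furan-2(5H)-one anti to the menthyloxy group, and the enolate is trapped by 15 anti to the new substituent to give the lactone F5 (carbinol epimers). Dithiane hydrolysis (MeI, CaCO3, aqueous MeCN) gives the keto lactone F6. LiAlH4 (THF, 0 °C) reduces ketone, lactone and acetal carbon to the tetraol F7 with loss of menthol. Brief treatment with catalytic camphorsulfonic acid in CH2Cl2 at 0 °C ionises both benzylic carbinols and closes them onto the primary hydroxyls to give the exo,exo furofuran 24, where the route is rejoined.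

Step 25. While the slow-to-cleave TIPS ethers are removed, fluoride may epimerise the α-aryl ketone carbon, induce retro-aldol loss of formaldehyde, or let the freed ortho-phenol cyclise onto the ketone and dehydrate to a benzofuran. The fallback exchanges the protecting groups before the labile stereocentre exists. It sets out from deoxybenzoin 27. n-Bu4NF/AcOH removes all four TIPS groups to give the tetrol F8. Et3SiOTf/Et3N (CH2Cl2, 0 °C) silylates the four hydroxyls and the enol in one operation to give the penta(triethylsilyl) enol ether F9. Hydroxymethylation under the conditions of step 24 gives the tetrakis(triethylsilyl) hydroxy ketone F10. Its far more labile TES ethers are removed with HF·pyridine buffered with pyridine in THF at 0 °C to give the target 30.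

Further compounds
F1 | step 16 | (E)-tert-butyldimethyl{[3-(DHB)prop-2-en-1-yl]oxy}silane | CC(C)(C)[Si](C)(C)OC/C=C/c1cc(OC)c2c(c1)[C@@H](CO[Si](C(C)C)(C(C)C)C(C)C)[C@@H](c1ccc(O[Si](C(C)C)(C(C)C)C(C)C)c(OC)c1)O2
F2 | step 16 | (1R,2R,3S,4S)-1,2-bis(TBS-oxymethyl)-3-(DHB)-4-(ArB)cyclobutane (all-trans) | COc1cc([C@@H]2[C@@H](CO[Si](C)(C)C(C)(C)C)[C@H](CO[Si](C)(C)C(C)(C)C)[C@H]2c3cc(OC)c4c(c3)[C@@H](CO[Si](C(C)C)(C(C)C)C(C)C)[C@@H](c3ccc(O[Si](C(C)C)(C(C)C)C(C)C)c(OC)c3)O4)cc(Br)c1O[Si](C(C)C)(C(C)C)C(C)C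
F3 | step 20 | (2S,3S)-7-methoxy-2-ArG-3-(TIPS-oxymethyl)-2,3-dihydro-1-benzofuran-5-carbaldehyde | O=Cc1cc(OC)c2c(c1)[C@@H](CO[Si](C(C)C)(C(C)C)C(C)C)[C@@H](c1ccc(O[Si](C(C)C)(C(C)C)C(C)C)c(OC)c1)O2
F4 | step 20 | 2-(DHB)-1,3-dithiane | C1CSC(SC1)c1cc(OC)c2c(c1)[C@@H](CO[Si](C(C)C)(C(C)C)C(C)C)[C@@H](c1ccc(O[Si](C(C)C)(C(C)C)C(C)C)c(OC)c1)O2
F5 | step 20 | (3S,4R,5R)-3-[hydroxy(ArB)methyl]-4-[2-(DHB)-1,3-dithian-2-yl]-5-(l-menthyloxy)dihydrofuran-2(3H)-one (carbinol epimers) | O=C1[C@H](C(O)c2cc(OC)c(O[Si](C(C)C)(C(C)C)C(C)C)c(Br)c2)[C@@H](C2(SCCCS2)c2cc(OC)c3c(c2)[C@@H](CO[Si](C(C)C)(C(C)C)C(C)C)[C@@H](c2ccc(O[Si](C(C)C)(C(C)C)C(C)C)c(OC)c2)O3)[C@H](O[C@@H]2C[C@H](C)CC[C@H]2C(C)C)O1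
F6 | step 20 | (3S,4R,5R)-3-[hydroxy(ArB)methyl]-4-[(DHB)carbonyl]-5-(l-menthyloxy)dihydrofuran-2(3H)-one (carbinol epimers) | O=C1[C@H](C(O)c2cc(OC)c(O[Si](C(C)C)(C(C)C)C(C)C)c(Br)c2)[C@@H](C(=O)c2cc(OC)c3c(c2)[C@@H](CO[Si](C(C)C)(C(C)C)C(C)C)[C@@H](c2ccc(O[Si](C(C)C)(C(C)C)C(C)C)c(OC)c2)O3)[C@H](O[C@@H]2C[C@H](C)CC[C@H]2C(C)C)O1
F7 | step 20 | (2R,3R)-2-[hydroxy(ArB)methyl]-3-[hydroxy(DHB)methyl]butane-1,4-diol (carbinol epimers) | OC[C@H](C(O)c1cc(OC)c(O[Si](C(C)C)(C(C)C)C(C)C)c(Br)c1)[C@H](CO)C(O)c1cc(OC)c2c(c1)[C@@H](CO[Si](C(C)C)(C(C)C)C(C)C)[C@@H](c1ccc(O[Si](C(C)C)(C(C)C)C(C)C)c(OC)c1)O2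
F8 | step 25 | fully desilylated deoxybenzoin, 1-(4-hydroxy-3-methoxyphenyl)-2-{2-hydroxy-3-methoxy-5-[(1S,3aR,4S,6aR)-4-{(2S,3S)-2-(4-hydroxy-3-methoxyphenyl)-3-(hydroxymethyl)-7-methoxy-2,3-dihydro-1-benzofuran-5-yl}tetrahydro-1H,3H-furo[3,4-c]furan-1-yl]phenyl}ethanone | COc1cc(C(=O)Cc2cc([C@H]3OC[C@H]4[C@@H]3CO[C@@H]4c3cc(OC)c4c(c3)[C@@H](CO)[C@@H](c3ccc(O)c(OC)c3)O4)cc(OC)c2O)ccc1O
F9 | step 25 | (Z)-triethylsilyl enol ether of F8 with all four hydroxyls as TES ethers | COc1cc(/C(O[Si](CC)(CC)CC)=C/c2cc([C@H]3OC[C@H]4[C@@H]3CO[C@@H]4c3cc(OC)c4c(c3)[C@@H](CO[Si](CC)(CC)CC)[C@@H](c3ccc(O[Si](CC)(CC)CC)c(OC)c3)O4)cc(OC)c2O[Si](CC)(CC)CC)ccc1O[Si](CC)(CC)CC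
F10 | step 25 | (2S)-hydroxymethyl ketone with the three phenols and the dihydrobenzofuran CH2OH as TES ethers | COc1cc(C(=O)[C@H](CO)c2cc([C@H]3OC[C@H]4[C@@H]3CO[C@@H]4c3cc(OC)c4c(c3)[C@@H](CO[Si](CC)(CC)CC)[C@@H](c3ccc(O[Si](CC)(CC)CC)c(OC)c3)O4)cc(OC)c2O[Si](CC)(CC)CC)ccc1O[Si](CC)(CC)CC
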